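The earlier runs and the new flask stem from a simulated flask for an exercise; noise was put on by code.

3 questions hang on this bench, two orders and the content of the north-west flask at 26 min, and this note is for whoever takes it over.

| flask | starting material | partner | target | time |
|---|---|---|---|---|
| south | 0.100 M | 0.300 M |  |  |
| south-west | 0.0400 M | 0.240 M |  |  |
| north | 0.150 M | 0.300 M |  |  |
| south-east | 0.100 M | 0.300 M | 0.0300 M |  |
| north-west | 0.100 M | 0.300 M |  | 26 min |

- south run (time / min: [target] / M): 0.29: 0.0049; 0.88: 0.0141; 1.7: 0.0230; 2.7: 0.0322; 3.8: 0.0382; 5.1: 0.0418; 6.5: 0.0444
- south-west run (time / min: [target] / M): 0.29: 0.0016; 0.88: 0.0048; 1.7: 0.0076; 2.7: 0.0106; 3.8: 0.0134; 5.1: 0.0153; 6.5: 0.0156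
- north run (time / min: [target] / M): 0.29: 0.0077; 0.88: 0.0207; 1.7: 0.0342; 2.7: 0.0471; 3.8: 0.0553; 5.1: 0.0615; 6.5: 0.0644
- south-east run (time / min: [target] / M): 0.29: 0.0342; 0.88: 0.0430; 1.7: 0.0517; 2.7: 0.0582; 3.8: 0.0629; 5.1: 0.0660; 6.5: 0.0668

(readings scatter by 3 × 10⁻⁴ M)

* the exponent of [partner] in the starting rate at the charge of the south run (at the point where two percent of the starting material have become target)
* the exponent of [starting material] in the starting rate at the charge of the south run (at the point where two percent of the starting material have become target) (one fixed amount of target, the same in the runs compared)
* target in the north-west run at 26 min, as a share of the starting material charged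

- Overall: starting material + partner -> target.
- Constant volume, constant temperature.
- "The second partner" is partner.
- An order is taken over about fifteen percent of the charge, up and down.

The north-west flask holds the charge of the south run, so the south run shows what it does up to 6.5 min. Starting material is the limiting reagent there, 0.100 M against 0.300 M of partner. The south-east run has that charge plus 0.0300 M of target, so we follow that added target by subtracting the south run. The gap is 0.0293 M at 0.29 min and 0.0224 M at 6.5 min, which reads as 0.0432 /min, the target's loss constant: the share of the target present that goes per minute.

A molecule of target present at 6.5 min therefore has a chance of 0.430 of still being there at 26 min. Do not take the flat top of the south run for an end point: at 6.5 min its loss of 0.00192 M/min is about equal to its last rise of 0.00186 M/min. Making is then 0.00378 M/min, down from 0.0169 M/min at the first reading. That fall gives 0.230 /min, so about 0.0164 M is still to come. Our own reckoning for the north-west flask, which counts that amount as if it were already there at 6.5 min, is 26.2 % of the charge.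

The forecast gives 49 % (range 46 % to 56 %), more than ours, with orders 1 in starting material and 0.8 in partner: “This suggests decaying activity and/or reversibility.”

The north-west flask holds 25.1 % of its charge at 26 min, and the orders are 1.0 in starting material and 1.0 in partner.

    starting material + partner → target + by-product (0.6240 /M/min)
    target → decomposed product (0.04362 /min)
    starting material → decomposed substrate (0.08880 /min)

Where two percent of the starting material have become target, the south-east run goes at 0.92 of the south run's rate. Counted back with the loss constant, as if all of it had been there at 6.5 min, the 0.0251 M of target in the north-west flask stands for 0.0584 M at that time. In the north run at 6.5 min, the same constant puts the loss at 0.00278 M/min, against a last net rise of 0.00207 M/min.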